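Coupling partner is conserved in a closed flask, free or bound, and each tris adduct holds 3 of it, so c(tris adduct) can't pass the partner charge divided by 3. For Sunday's flask that gives 83.3% of the substrate charged: this is the tris ceiling, the partner charge over 3 times the substrate charge.

| flask | substrate | coupling partner | remark | time |
|---|---|---|---|---|
| ochre | 0.50 M | 0.36 M | run made earlier |  |
| amber | 0.50 M | 1.9 M | run made earlier |  |
| Sunday's | 0.50 M | 1.25 M |  | 25 h |
| Tuesday's | 0.50 M | 0.250 M |  | 25 h |
| Friday's | 0.50 M | 1.50 M |  | 25 h |

| run | time / h | tris adduct / % |
|---|---|---|
| ochre | 1.00 | 1.1 |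
| ochre | 1.50 | 3.7 |
| ochre | 2.50 | 9.5 |
| ochre | 4.00 | 8.8 |
| ochre | 5.00 | 10.6 |
| ochre | 8.00 | 7.8 |
| ochre | 12.0 | 6.4 |
| amber | 0.667 | 35.3 |
| amber | 2.00 | 74.0 |
| amber | 4.00 | 90.0 |
| amber | 5.00 | 91.9 |
| amber | 8.00 | 93.3 |
| amber | 10.0 | 95.7 |
| amber | 12.0 | 94.4 |

(scatter of a reading: 1 percentage point)

* which of these holds the largest part of the substrate at the end of Sunday's (tris adduct / bis adduct / single product / substrate)
* which of these holds the largest part of the substrate at the end of Tuesday's (tris adduct / bis adduct / single product / substrate)
* which of these holds the largest part of the substrate at the end of Friday's (tris adduct / bis adduct / single product / substrate)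
* final tris adduct in Sunday's, as a percentage of the substrate charged

In the amber run the ceiling is 127%, above the charge, so the substrate itself is the limit, and the last reading there is 94.4%. Scaling Sunday's ceiling by that reading gave me 78.7%.

The weak link was that scaling: amber reads 93.3% at 8.00 h and 94.4% at 12.0 h, but ochre sinks. The ochre run must keep 28.0% of its substrate or more, and its tris adduct reads 10.6% at 5.00 h and 6.4% at 12.0 h. I took that, as a guess from these two readings, for a loss of 0.0721 h⁻¹ while substrate is present.

Amber reads 74.0% at 2.00 h. Stretching that time by the ratio of partner charges gave 3.04 h for Sunday's flask, and I applied the ochre loss over that time with a factor of 0.5, my guess for the substrate present on average. That keeps 89.6% of the ceiling, so I committed to 74.7%.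

The forecast, which differs from my reckoning, named tris adduct, substrate and tris adduct for Sunday's, Tuesday's and Friday's, with 50% for Sunday's: “Near-statistical distribution gives tris around 50%”.

The flasks gave tris adduct, substrate and tris adduct, and Sunday's ended at 69.7%, which is 83.7% of its ceiling.

    substrate + coupling partner → single product (k = 0.0180 M⁻¹ min⁻¹)
    coupling partner + single product → bis adduct (k = 0.0390 M⁻¹ min⁻¹)
    coupling partner + bis adduct → tris adduct (k = 0.0780 M⁻¹ min⁻¹)
    substrate + tris adduct → side product (k = 0.00250 M⁻¹ min⁻¹)

In Sunday's flask the rate constant of partner with bis adduct stands 2.0 times that of partner with single product, and bis adduct ends at 4.09% against 69.7% of tris adduct. The neighbour of Sunday's with 0.30 M of substrate has a ceiling of 139%, above the charge, so substrate becomes the limiting reagent and the bound is the whole charge; that flask gave 96.4%, with 3.62% of side product.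

(Readings and results stem from a simulated flask for an exercise; the scatter is artificial.)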